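The 2,6,6-trimethylcyclohexene ring (C1 bears the side chain, C2 the vinylic methyl, C6 the gem-dimethyl group) is treated as a Diels–Alder adduct: the tetrasubstituted C1=C2 bond lies between the allylic CH2 (C3) and quaternary C6, and C4–C5 is a plain ethylene unit. A Lewis-acid-promoted [4+2] cycloaddition of acrolein to an acyclic dienyne (a 3-alkyl-2,4-dimethylpenta-1,3-diene) forms C3–C4, C5–C6, the quaternary centre and the ring at once; the formyl group is then removed. The alkyne becomes an E-vinyl iodide, joined by a Heck reaction to an (R)-2-methyl-2-vinylchroman from asymmetric allylic etherification.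

Key step: step 4

Assumption: the (R,R) enantiomer of the diphosphine ligand in step 12 is taken to deliver the (R)-chroman from the E-carbonate; should the sense be the reverse, the (S,S) ligand is used with no other change.

Step 1
Reactants: 1 N-methoxy-N,2-dimethylpropanamide; 2 prop-1-en-2-ylmagnesium bromide
Product: 3 2,4-dimethylpent-1-en-3-one
Conditions: THF, 0 °C; then cold 1 M HCl
Reagents that add atoms: none
Why: Weinreb ketone synthesis, in which the chelated tetrahedral magnesium adduct resists a second addition and collapses to the enone only on acidic quench.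

Step 2
Reactants: 3 2,4-dimethylpent-1-en-3-one
Product: 5 2,4-dimethylpenta-1,3-dien-3-yl trifluoromethanesulfonate, via lithium dienolate 4 (not isolated)
Conditions: LiN(iPr)2 (LDA), THF, −78 °C; then PhNTf2, −78 → 0 °C; aq. NH4Cl
Reagents that add atoms: N-phenylbis(trifluoromethanesulfonimide), FC(F)(F)S(=O)(=O)N(c1ccccc1)S(=O)(=O)C(F)(F)F
Why: Kinetic deprotonation at the only α-position bearing a hydrogen (the isopropyl CH) gives the cross-conjugated dienolate, and its O-sulfonylation (enol triflate formation) sets the diene constitution without any regiochemical choice.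

Step 3
Reactants: 5 2,4-dimethylpenta-1,3-dien-3-yl trifluoromethanesulfonate; 6 (4-bromobut-1-yn-1-yl)trimethylsilane
Product: 8 trimethyl[6-methyl-5-(propan-2-ylidene)hept-6-en-1-yn-1-yl]silane, via Grignard reagent 7 (not isolated)
Conditions: 6, Mg, THF, 40 °C; then 5, Fe(acac)3 (5 mol%), THF/NMP, −30 → 0 °C
Reagents that add atoms: none
Why: Iron-catalysed Kumada-type cross-coupling of an alkenyl triflate with a primary alkyl Grignard reagent is fast at low temperature, tolerates the silylalkyne and replaces OTf by the four-carbon chain with the diene left intact.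

Step 4
Reactants: 8 trimethyl[6-methyl-5-(propan-2-ylidene)hept-6-en-1-yn-1-yl]silane; 9 acrolein
Product: 10 rac-2,2,4-trimethyl-3-[4-(trimethylsilyl)but-3-yn-1-yl]cyclohex-3-ene-1-carbaldehyde
Conditions: Me2AlCl (0.3 equiv), acrolein (3 equiv), CH2Cl2, −78 → −20 °C
Reagents that add atoms: none
Why: Me2AlCl-bound acrolein is attacked at its β-carbon (future C4) by the unsubstituted CH2 terminus of the diene (future C3) in a strongly asynchronous polar [4+2] cycloaddition, and the developing tertiary allyl cation at the CMe2 terminus (future C6) is captured by the enolate α-carbon (future C5), so that C3–C4, C5–C6 and the quaternary centre arise together while the inner diene carbons become the tetrasubstituted C1=C2 alkene. The closest known reaction type is the Lewis-acid-catalysed Diels–Alder reaction of enals with cis-terminally substituted dienes such as 2,4-dimethylpenta-1,3-diene. The cyclohexene ring closes by intermolecular [4+2] annulation, the second bond forming as a six-membered collapse of the allyl cation–enolate pair. The only new stereocentre, the formyl-bearing carbon, is formed racemic and needs no control because step 5 removes it. The step needs periselectivity for the six-membered ring over cyclobutane or ene products, which the alkyl group on the central diene carbon should secure by twisting the diene toward a cisoid geometry and which collapse at the tertiary allyl terminus favours; the silyl-capped alkyne is inert. Regiochemistry is immaterial, since either orientation forms the same two ring bonds and the formyl group is deleted.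

Step 5
Reactants: 10 rac-2,2,4-trimethyl-3-[4-(trimethylsilyl)but-3-yn-1-yl]cyclohex-3-ene-1-carbaldehyde
Product: 11 trimethyl[4-(2,6,6-trimethylcyclohex-1-en-1-yl)but-1-yn-1-yl]silane
Conditions: RhCl(PPh3)3 (1.05 equiv), toluene, 110 °C
Reagents that add atoms: none
Why: Tsuji–Wilkinson decarbonylation (formyl C–H oxidative addition, CO extrusion, C–H reductive elimination) replaces CHO by H, turning C5 into a plain CH2 and erasing the racemic centre, while the hindered silylalkyne and the tetrasubstituted alkene stay out of the way.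

Step 6
Reactants: 11 trimethyl[4-(2,6,6-trimethylcyclohex-1-en-1-yl)but-1-yn-1-yl]silane
Product: 12 2-(but-3-yn-1-yl)-1,3,3-trimethylcyclohex-1-ene
Conditions: K2CO3 (0.2 equiv), MeOH, rt
Reagents that add atoms: none
Why: Base-catalysed methanolysis of the C(sp)–Si bond (protodesilylation) frees the terminal alkyne needed for carbometalation.

Step 7
Reactants: 12 2-(but-3-yn-1-yl)-1,3,3-trimethylcyclohex-1-ene
Product: 14 2-[(3E)-4-iodo-3-methylbut-3-en-1-yl]-1,3,3-trimethylcyclohex-1-ene, via alkenyldimethylalane 13 (not isolated)
Conditions: AlMe3, Cp2ZrCl2 (25 mol%), CH2Cl2, 0 °C → rt; then I2, THF, −30 → 0 °C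
Reagents that add atoms: trimethylaluminium, C[Al](C)C; iodine, II
Why: Negishi zirconium-catalysed carboalumination adds methyl and aluminium syn across the terminal alkyne with methyl at the internal carbon, and iodinolysis of the C–Al bond with retention gives the E trisubstituted vinyl iodide.

Step 8
Reactants: 15 methyl 4-hydroxy-3-iodobenzoate; 16 but-3-en-2-ol
Product: 17 methyl 4-hydroxy-3-(3-oxobutyl)benzoate
Conditions: Pd(OAc)2 (3 mol%), NaHCO3, n-Bu4NCl, DMF, 50 °C
Reagents that add atoms: none
Why: Heck reaction of an aryl iodide with a secondary allylic alcohol, in which β-hydride elimination toward the carbinol gives an enol that tautomerises to the β-aryl ketone (drawn in its open form, which may equilibrate with the cyclic hemiketal).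

Step 9
Reactants: 17 methyl 4-hydroxy-3-(3-oxobutyl)benzoate; 18 triethyl phosphonoacetate
Product: 20 methyl 3-[(3E)-5-ethoxy-3-methyl-5-oxopent-3-en-1-yl]-4-hydroxybenzoate, via sodium phosphonate carbanion 19 (not isolated)
Conditions: NaH (2.6 equiv), THF, 0 °C → 50 °C; cold aq. NH4Cl; chromatography
Reagents that add atoms: none
Why: Horner–Wadsworth–Emmons olefination of the methyl ketone should favour the E-enoate (ester trans to the larger arylethyl group), the minor Z isomer being removed by chromatography, and the phenoxide does not add to the enoate in aprotic medium because the resulting ester enolate would be far more basic.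

Step 10
Reactants: 20 methyl 3-[(3E)-5-ethoxy-3-methyl-5-oxopent-3-en-1-yl]-4-hydroxybenzoate
Product: 21 methyl 4-hydroxy-3-[(3E)-5-hydroxy-3-methylpent-3-en-1-yl]benzoate
Conditions: iBu2AlH (DIBAL-H, 3.3 equiv), CH2Cl2, −78 °C; aq. potassium sodium tartrate work-up
Reagents that add atoms: none
Why: iBu2AlH 1,2-reduction of the enoate to the allylic alcohol, the first equivalent turning the phenol into an aluminium phenoxide whose para donation deactivates the aryl methyl ester, which should therefore survive at −78 °C.

Step 11
Reactants: 21 methyl 4-hydroxy-3-[(3E)-5-hydroxy-3-methylpent-3-en-1-yl]benzoate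
Product: 22 methyl 4-hydroxy-3-{(3E)-5-[(methoxycarbonyl)oxy]-3-methylpent-3-en-1-yl}benzoate
Conditions: ClCO2Me (1.1 equiv), pyridine, CH2Cl2, −20 → 0 °C
Reagents that add atoms: methyl chloroformate, COC(=O)Cl
Why: O-acylation with a chloroformate under weakly basic conditions should select the neutral primary allylic alcohol over the poorly nucleophilic, ester-deactivated phenol.

Step 12
Reactants: 22 methyl 4-hydroxy-3-{(3E)-5-[(methoxycarbonyl)oxy]-3-methylpent-3-en-1-yl}benzoate
Product: 23 methyl (2R)-2-ethenyl-2-methyl-3,4-dihydro-2H-chromene-6-carboxylate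
Conditions: Pd2(dba)3·CHCl3 (2 mol%), (1R,2R)-N,N′-bis[2-(diphenylphosphino)benzoyl]cyclohexane-1,2-diamine (6 mol%), AcOH (1 equiv), CH2Cl2, rt
Reagents that add atoms: none
Why: Intramolecular Tsuji–Trost asymmetric allylic etherification, in which ionisation gives interconverting π-allyl palladium diastereomers (acetic acid assists equilibration) and the chiral diphosphine pocket lets the phenol attack the more substituted allyl terminus (6-exo) on one enantiotopic face, setting the (R) quaternary C2.

Step 13
Reactants: 14 2-[(3E)-4-iodo-3-methylbut-3-en-1-yl]-1,3,3-trimethylcyclohex-1-ene; 23 methyl (2R)-2-ethenyl-2-methyl-3,4-dihydro-2H-chromene-6-carboxylate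
Product: 24 methyl (2R)-2-methyl-2-[(1E,3E)-4-methyl-6-(2,6,6-trimethylcyclohex-1-en-1-yl)hexa-1,3-dien-1-yl]-3,4-dihydro-2H-chromene-6-carboxylate
Conditions: Pd(OAc)2 (10 mol%), Ag2CO3 (1.2 equiv), DMF, 50 °C, dark
Reagents that add atoms: none
Why: Heck reaction in which the alkenylpalladium species adds to the unhindered CH2 terminus of the vinyl group and syn β-hydride elimination (the quaternary neighbour offers no hydrogen) gives the E,E-diene with retention of the vinyl iodide geometry, silver carbonate suppressing Pd–H re-addition and the stereocentre staying untouched.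

Step 14
Reactants: 24 methyl (2R)-2-methyl-2-[(1E,3E)-4-methyl-6-(2,6,6-trimethylcyclohex-1-en-1-yl)hexa-1,3-dien-1-yl]-3,4-dihydro-2H-chromene-6-carboxylate
Product: 25 (2R)-2-methyl-2-[(1E,3E)-4-methyl-6-(2,6,6-trimethylcyclohex-1-en-1-yl)hexa-1,3-dien-1-yl]-3,4-dihydro-2H-chromene-6-carboxylic acid
Conditions: LiOH·H2O, THF/MeOH/H2O, 40 °C; then cold 1 M HCl to pH 4
Reagents that add atoms: lithium hydroxide, [Li+].[OH-]
Why: Saponification of the aryl methyl ester, whose basic conditions and brief, cold, mildly acidic work-up should spare the tertiary allylic aryl ether, the polyene geometry and the stereocentre.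

Compound list
1 | N-methoxy-N,2-dimethylpropanamide | CC(C)C(=O)N(C)OC | starting material
2 | prop-1-en-2-ylmagnesium bromide | C=C(C)[Mg]Br | starting material
3 | 2,4-dimethylpent-1-en-3-one | C=C(C)C(=O)C(C)C | intermediate
4 | lithium 2,4-dimethylpenta-1,3-dien-3-olate (not isolated) | C=C(C)C(O[Li])=C(C)C | intermediate
5 | 2,4-dimethylpenta-1,3-dien-3-yl trifluoromethanesulfonate | C=C(C)C(OS(=O)(=O)C(F)(F)F)=C(C)C | intermediate
6 | (4-bromobut-1-yn-1-yl)trimethylsilane | C[Si](C)(C)C#CCCBr | starting material
7 | [4-(trimethylsilyl)but-3-yn-1-yl]magnesium bromide (not isolated) | C[Si](C)(C)C#CCC[Mg]Br | intermediate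
8 | trimethyl[6-methyl-5-(propan-2-ylidene)hept-6-en-1-yn-1-yl]silane | C=C(C)C(CCC#C[Si](C)(C)C)=C(C)C | intermediate
9 | acrolein (prop-2-enal) | C=CC=O | starting material
10 | rac-2,2,4-trimethyl-3-[4-(trimethylsilyl)but-3-yn-1-yl]cyclohex-3-ene-1-carbaldehyde | O=CC1CCC(C)=C(CCC#C[Si](C)(C)C)C1(C)C | intermediate
11 | trimethyl[4-(2,6,6-trimethylcyclohex-1-en-1-yl)but-1-yn-1-yl]silane | CC1=C(CCC#C[Si](C)(C)C)C(C)(C)CCC1 | intermediate
12 | 2-(but-3-yn-1-yl)-1,3,3-trimethylcyclohex-1-ene | CC1=C(CCC#C)C(C)(C)CCC1 | intermediate
13 | dimethyl[(1E)-2-methyl-4-(2,6,6-trimethylcyclohex-1-en-1-yl)but-1-en-1-yl]alane (not isolated) | CC1=C(CC/C(C)=C/[Al](C)C)C(C)(C)CCC1 | intermediate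
14 | 2-[(3E)-4-iodo-3-methylbut-3-en-1-yl]-1,3,3-trimethylcyclohex-1-ene | CC1=C(CC/C(C)=C/I)C(C)(C)CCC1 | intermediate
15 | methyl 4-hydroxy-3-iodobenzoate | COC(=O)c1ccc(O)c(I)c1 | starting material
16 | but-3-en-2-ol | CC(O)C=C | starting material
17 | methyl 4-hydroxy-3-(3-oxobutyl)benzoate | COC(=O)c1ccc(O)c(CCC(C)=O)c1 | intermediate
18 | triethyl phosphonoacetate | CCOC(=O)CP(=O)(OCC)OCC | starting material
19 | sodium salt of triethyl phosphonoacetate (not isolated) | CCOC(=O)[CH-]P(=O)(OCC)OCC.[Na+] | intermediate
20 | methyl 3-[(3E)-5-ethoxy-3-methyl-5-oxopent-3-en-1-yl]-4-hydroxybenzoate | CCOC(=O)/C=C(\C)CCc1cc(C(=O)OC)ccc1O | intermediate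
21 | methyl 4-hydroxy-3-[(3E)-5-hydroxy-3-methylpent-3-en-1-yl]benzoate | OC/C=C(\C)CCc1cc(C(=O)OC)ccc1O | intermediate
22 | methyl 4-hydroxy-3-{(3E)-5-[(methoxycarbonyl)oxy]-3-methylpent-3-en-1-yl}benzoate | COC(=O)OC/C=C(\C)CCc1cc(C(=O)OC)ccc1O | intermediate
23 | methyl (2R)-2-ethenyl-2-methyl-3,4-dihydro-2H-chromene-6-carboxylate | C=C[C@@]1(C)CCc2cc(C(=O)OC)ccc2O1 | intermediate
24 | methyl (2R)-2-methyl-2-[(1E,3E)-4-methyl-6-(2,6,6-trimethylcyclohex-1-en-1-yl)hexa-1,3-dien-1-yl]-3,4-dihydro-2H-chromene-6-carboxylate | CC1=C(CC/C(C)=C/C=C/[C@@]2(C)CCc3cc(C(=O)OC)ccc3O2)C(C)(C)CCC1 | intermediate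
25 | (2R)-2-methyl-2-[(1E,3E)-4-methyl-6-(2,6,6-trimethylcyclohex-1-en-1-yl)hexa-1,3-dien-1-yl]-3,4-dihydro-2H-chromene-6-carboxylic acid | CC1=C(CC/C(C)=C/C=C/[C@@]2(C)CCc3cc(C(=O)O)ccc3O2)C(C)(C)CCC1 | target

Total step count: 14. Longest linear sequence: 9 steps (steps 1–7, then 13 and 14); the chroman branch (steps 8–12) joins at step 13.

Steps most likely to fail

Step 4. The twisted, fully substituted diene may not reach a cisoid geometry before the zwitterionic intermediate collapses, so that four-membered-ring or ene-type products form, or acrolein polymerises under the Lewis acid. The fallback keeps the same two-bond annulation but changes the 2π partner to a cation (ionic Diels–Alder reaction). Setting out from 8, 2-vinyl-1,3-dioxolane with catalytic TfOH in CH2Cl2 at −78 °C generates an alkoxyallyl cation, a class of dienophile known to add stepwise to 1,1-disubstituted dienes that resist neutral dienophiles. This should give racemic 2-{2,2,4-trimethyl-3-[4-(trimethylsilyl)but-3-yn-1-yl]cyclohex-3-en-1-yl}-1,3-dioxolane F1. Hydrolysis of the acetal (PPTS, wet acetone) brings the fallback back to the route at 10.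

Step 13. Migratory insertion may take the wrong regiochemistry, β-aryloxide elimination may open the pyran ring, or Pd–H re-addition may scramble the diene geometry. The fallback replaces the Heck reaction by a cross-coupling of two defined alkenyl partners. Setting out from 23, ozonolysis (O3, CH2Cl2/MeOH, −78 °C; Me2S) should give methyl (2R)-2-formyl-2-methyl-3,4-dihydro-2H-chromene-6-carboxylate F2. Takai olefination (CrCl2, CHI3, THF) then gives methyl (2R)-2-[(E)-2-iodoethenyl]-2-methyl-3,4-dihydro-2H-chromene-6-carboxylate F3. Negishi coupling of F3 with the alkenylalane 13 (made from 12 as in step 7, iodine omitted; ZnCl2, Pd(PPh3)4, THF, rt) comes back to the route at 24, each alkene geometry being carried in unchanged from its own coupling partner.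

Step 12. Equilibration of the diastereomeric π-allyl intermediates may be incomplete before C–O bond formation, eroding enantiofacial selectivity, or induction may run in the unwanted sense. The fallback sets the stereocentre by reagent-controlled epoxidation instead. Setting out from 21, Sharpless asymmetric epoxidation (stoichiometric Ti(OiPr)4, L-(+)-diethyl tartrate, t-BuOOH, 4 Å sieves, CH2Cl2, −20 °C) should give methyl 4-hydroxy-3-{2-[(2S,3S)-3-(hydroxymethyl)-2-methyloxiran-2-yl]ethyl}benzoate F4. Acid-promoted 6-exo opening at the tertiary epoxide carbon by the phenol (cat. camphorsulfonic acid, CH2Cl2, 0 °C), with inversion, gives methyl (2R)-2-[(1S)-1,2-dihydroxyethyl]-2-methyl-3,4-dihydro-2H-chromene-6-carboxylate F5. Garegg–Samuelsson deoxygenation of the vicinal diol (PPh3, I2, imidazole, toluene, reflux) comes back to the route at 23.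

Further compounds
F1 | step 4 | rac-2-{2,2,4-trimethyl-3-[4-(trimethylsilyl)but-3-yn-1-yl]cyclohex-3-en-1-yl}-1,3-dioxolane | C[Si](C)(C)C#CCCC1=C(C)CCC(C2OCCO2)C1(C)C
F2 | step 13 | methyl (2R)-2-formyl-2-methyl-3,4-dihydro-2H-chromene-6-carboxylate | O=C[C@@]1(C)CCc2cc(C(=O)OC)ccc2O1
F3 | step 13 | methyl (2R)-2-[(E)-2-iodoethenyl]-2-methyl-3,4-dihydro-2H-chromene-6-carboxylate | I/C=C/[C@@]1(C)CCc2cc(C(=O)OC)ccc2O1
F4 | step 12 | methyl 4-hydroxy-3-{2-[(2S,3S)-3-(hydroxymethyl)-2-methyloxiran-2-yl]ethyl}benzoate | OC[C@@H]1O[C@@]1(C)CCc1cc(C(=O)OC)ccc1O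
F5 | step 12 | methyl (2R)-2-[(1S)-1,2-dihydroxyethyl]-2-methyl-3,4-dihydro-2H-chromene-6-carboxylate | OC[C@H](O)[C@@]1(C)CCc2cc(C(=O)OC)ccc2O1
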